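It is tempting to read a half-life off these runs and carry it to the flask, but that would be a mistake here. In the flask, partner is charged at 0.200 M, equal to the two substrates together, so neither is in excess and the decay isn't exponential.

| flask | left-handed substrate | right-handed substrate | partner | precatalyst | impurity | remark | time |
|---|---|---|---|---|---|---|---|
| north | 0.14 M | 0.14 M | 2 equiv | 0.2 mol% | 92 µM | run made earlier |  |
| east | 0.22 M | 0.22 M | 2 equiv | 0.2 mol% | 92 µM | run made earlier |  |
| flask | 0.10 M | 0.10 M | 2.00 equiv | 0.2 mol% | 92 µM |  | 4.0 min |

- north (time / min: left-handed product / %, right-handed product / %, left-handed substrate / %): 0.200: 20.0, 12.5, 33.4; 0.333: 36.7, 23.7, 20.7; 0.417: 44.5, 24.5, 13.7; 0.667: 51.3, 30.4, 8.6; 1.00: 55.4, 31.6, 5.1; 1.50: 58.9, 33.4, 4.6; 2.50: 60.7, 35.2, 1.1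
- east (time / min: left-handed product / %, right-handed product / %, left-handed substrate / %): 0.333: 53.4, 31.7, 5.3; 0.667: 59.3, 33.2, 3.5; 1.00: 59.1, 33.7, 1.6; 1.33: 61.3, 36.5, 0; 1.50: 61.0, 34.8, 0.8; 2.00: 63.9, 37.5, 0.5; 2.50: 63.3, 36.3, 1.6

(each reading ± 1 percentage point)

1. left-handed product and right-handed product together, in percent of the left-handed substrate and right-handed substrate charged together, at 4.0 min
2. excess of left-handed product over right-handed product in the product at 4.0 min
3. whether the exchange between left-handed substrate and right-handed substrate keeps pace with the reaction: how far the product's excess at 4.0 min gets from its value without exchange to its value with instant exchange (above 80 % keeps pace, below 20 % hardly takes part, else lags behind)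

- free catalyst is single-handed; left-handed substrate and right-handed substrate are mirror images of each other, charged as a racemate, each of them at the stated concentration
- steps that have been proposed: partner + free catalyst + right-handed substrate -> free catalyst + right-handed product; free catalyst + impurity -> spent catalyst; left-handed substrate <-> right-handed substrate; partner + precatalyst -> free catalyst + spent reagent; partner + free catalyst + left-handed substrate -> free catalyst + left-handed product
- an excess is below zero if the other one leads

Each turnover takes one partner and one substrate, so [partner] ≈ [substrates] throughout, and the rate goes as [catalyst]·[substrates] squared. Integrated, the ratio H of reacted to unreacted substrate grows on a straight line: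

H = κ · [partner charged] · [catalyst] · t

We take [catalyst] as the charge minus the impurity, assuming one impurity spends one catalyst. That leaves 108 µM in the flask and 188 µM in north.

First pass: north at 0.417 min has H = 2.23, which gives κ = 1690 M⁻² s⁻¹ and, for the flask at 4.0 min, y = 89.8 %.

The weak link is the start, since the precatalyst has to open first. So we take the slope instead: κ, the reading of H gained per time, per [partner charged] and [catalyst], from north's H of 12.0 at 1.50 min:

κ = 2850 M⁻² s⁻¹, lag τ = 0.170 min

H(flask) = κ · [partner charged] · [catalyst] · (t − τ) = 14.2, so y = 93.4 %

East's noisier slope, 2160 M⁻² s⁻¹, gives 91.5 %, and we hold that as our low end.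

North's left-handed product reads 58.9 %, more than half the charge, so the substrates exchange. We therefore expect the flask to keep pace, with the excess read from north's last row, 26.6 %.

The forecast says y = 87 % (78 % to 94 %), lower than ours, with eP = 27 % (24 % to 30 %) and keeps pace, on the grounds “So exchange is fast”.

The flask gives y = 94.9 %, eP = 26.6 % and keeps pace, at 99.6 % of the way.

    partner + free catalyst + right-handed substrate → free catalyst + right-handed product (k = 3300 M⁻² s⁻¹)
    free catalyst + impurity → spent catalyst (k = 97000 M⁻¹ s⁻¹)
    left-handed substrate ⇌ right-handed substrate (k = 3.40 s⁻¹)
    partner + precatalyst → free catalyst + spent reagent (k = 0.310 M⁻¹ s⁻¹)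
    partner + free catalyst + left-handed substrate → free catalyst + left-handed product (k = 5700 M⁻² s⁻¹)

Its H is 18.6, which puts κ at 3747 M⁻² s⁻¹, above our reading of 2850 M⁻² s⁻¹. Now take the neighbour charged with 0.500 equiv of partner. Partner becomes the limiting reagent, with a ceiling of y = 25.0 %. The substrates stay above 0.150 M, so partner decays pseudo-first-order. At 4.00 min this neighbour holds 26.1 % of its catalyst as free catalyst and 27.9 % still as precatalyst, and κ with that [catalyst] gives partner a half-life of about 0.517 min, shorter than the 4.0 min allowed. That neighbour gives y = 24.9 %, with 0.17 % of its partner left.

Readings and results are simulated for an exercise.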